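## Retrosynthetic overview

Numbering (cembrane): C1 = ring-fusion CH bearing the lactone α-carbon C15 (C16 = carbonyl, C17 = exocyclic CH2); C14 = lactone O–CH; C13 = neighbouring CH(OAc); C11=C12(Me) and C7=C8(Me) = the E-alkenes; C4 = C(Me)OH; C3 = CH(OAc).
1. Endgame: 23 ⇐ diacetylation of the C3/C13 diol 22 ⇐ Eschenmoser methylenation at C15 of the 17-nor lactone 17.
2. Key disconnection C13–C14: the anti O13/O14 glycol allylic to C11=C12 is the retron of a reductive enal–aldehyde (cross-pinacol) coupling. Because O14 is γ and O3 is δ to the carboxyl C16, the open dialdehyde 13 carries C16 as a temporary δ-lactone on O3, which passes the acyl group to O14 once the 14-membered ring is closed.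
3. 13 ⇐ trans-4,6-disubstituted δ-lactone by conjugate addition of a formyl anion equivalent (C14) to dihydropyranone 10 (C1 set from C3) ⇐ (2R,3R)-2,3-epoxyfarnesol by propiolate chain extension, Lindlar reduction and invertive 6-exo lactonisation (C3 and C4 set); farnesol supplies C2–C13 with both E-alkenes.
4. Ring order: temporary δ-lactone (step 4) → 14-membered carbocycle and γ-lactone in one operation (step 8) → exocyclic methylene (step 10).

Key step: step 8

Remark on the chemistry: the tertiary C4 hydroxyl is assumed inert to the reagents of steps 5–8 and is carried unprotected; atom numbers in the steps are those defined above.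

## Route

Step 1
Reactants: 1 (2E,6E)-farnesol
Product: 2 (2R,3R)-2,3-epoxyfarnesol, [(2R,3R)-3-[(3E)-4,8-dimethylnona-3,7-dien-1-yl]-3-methyloxiran-2-yl]methanol
Conditions: Ti(OiPr)4 (cat.), D-(−)-diethyl tartrate (cat.), t-BuOOH, 4 Å molecular sieves, CH2Cl2, −20 °C
Reagents that add atoms: tert-butyl hydroperoxide, CC(C)(C)OO
Why: the Katsuki–Sharpless asymmetric epoxidation touches only the allylic-alcohol alkene, and the D-(−)-tartrate catalyst should deliver oxygen to the face that gives the (2R,3R)-epoxide, which fixes C4 directly and C3 after the inversion in step 4.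

Step 2
Reactants: 2 (2R,3R)-2,3-epoxyfarnesol; 3 triethyl orthopropiolate (3,3,3-triethoxyprop-1-yne)
Product: 6 ethyl 4-[(2R,3R)-3-[(3E)-4,8-dimethylnona-3,7-dien-1-yl]-3-methyloxiran-2-yl]but-2-ynoate, via epoxy triflate 4 (not isolated), via orthoester alkyne 5 (not isolated)
Conditions: Tf2O, 2,6-lutidine, CH2Cl2, −78 °C; then LiC≡CC(OEt)3 (from 3 and n-BuLi), THF/DMPU, −78 → −30 °C; then AcOH/H2O/THF, 0 °C
Reagents that add atoms: water, O
Why: SN2 alkylation of a non-stabilised lithium acetylide by the primary epoxy triflate is faster than epoxide opening when no Lewis acid is present, and mild aqueous acid then converts the orthoester into the ethyl ester without touching the epoxide stereocentres.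

Step 3
Reactants: 6 ethyl epoxy-ynoate
Product: 7 ethyl (2Z)-4-[(2R,3R)-3-[(3E)-4,8-dimethylnona-3,7-dien-1-yl]-3-methyloxiran-2-yl]but-2-enoate
Conditions: H2 (1 atm), Pd/CaCO3 poisoned with Pb(OAc)2 (Lindlar catalyst), quinoline, EtOAc, 0 °C → rt
Reagents that add atoms: none
Why: Lindlar semihydrogenation adds H2 syn to the alkyne only, giving the (Z)-enoate required for ring closure while the trisubstituted alkenes and the epoxide are inert.

Step 4
Reactants: 7 ethyl (Z)-epoxy-enoate
Product: 9 (6S)-6-[(2R,5E)-2-hydroxy-6,10-dimethylundeca-5,9-dien-2-yl]-5,6-dihydro-2H-pyran-2-one, via epoxy acid 8 (not isolated)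
Conditions: LiOH, THF/H2O, 0 °C; then 1 M HCl to pH 3; camphorsulfonic acid (cat.), CH2Cl2, 0 °C → rt
Reagents that add atoms: lithium hydroxide, [Li+].[OH-]
Why: saponification followed by acid-catalysed epoxy-acid lactonisation is a 6-exo SN2 attack of the carboxyl group on the secondary carbon C3 with inversion, the tertiary C4–O bond staying intact, so the anti (3S,4R) relationship results and C3–O and C16 are tied up in the temporary δ-lactone.

Step 5
Reactants: 9 hydroxy dihydropyranone
Product: 10 (6S)-6-[(2R,5E,9E)-2,11-dihydroxy-6,10-dimethylundeca-5,9-dien-2-yl]-5,6-dihydro-2H-pyran-2-one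
Conditions: SeO2 (cat.), t-BuOOH, salicylic acid (cat.), CH2Cl2, 0 °C → rt
Reagents that add atoms: tert-butyl hydroperoxide, CC(C)(C)OO (oxygen relayed through SeO2, O=[Se]=O)
Why: the SeO2/t-BuOOH allylic oxidation (ene reaction then [2,3]-shift) should attack the most electron-rich and least hindered gem-dimethyl alkene at its (E)-methyl group, giving the (E)-allylic alcohol that becomes C13 and leaving the electron-poor lactone alkene alone.

Step 6
Reactants: 10 diol dihydropyranone; 11 1,3-dithiane
Product: 12 (4R,6S)-4-(1,3-dithian-2-yl)-6-[(2R,5E,9E)-2,11-dihydroxy-6,10-dimethylundeca-5,9-dien-2-yl]oxan-2-one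
Conditions: 11 (3.5 equiv), n-BuLi, THF/HMPA, −78 °C; then 10, −78 → −40 °C; aq. NH4Cl
Reagents that add atoms: none
Why: conjugate (1,4-) addition of 2-lithio-1,3-dithiane as a solvent-separated ion pair should occur axially and anti to the C3 substituent of the half-chair dihydropyranone, giving the trans-4,6-disubstituted lactone and so setting C1 (R), the first two equivalents of the reagent serving only to deprotonate the two hydroxyl groups.

Step 7
Reactants: 12 dithiane diol
Product: 13 (2E,6E,10R)-10-[(2S,4R)-4-formyl-6-oxooxan-2-yl]-10-hydroxy-2,6-dimethylundeca-2,6-dienal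
Conditions: Dess–Martin periodinane (excess), MeCN/CH2Cl2/H2O (8:1:1), 0 °C → rt; crude product used directly
Reagents that add atoms: water, O
Why: Dess–Martin periodinane in wet acetonitrile both oxidises the allylic alcohol to the enal and cleaves the dithiane (hypervalent-iodine dethioacetalisation) in one mild, weakly acidic operation that should not epimerise C1.

Step 8
Reactants: 13 enal–aldehyde δ-lactone
Product: 17 (1R,3S,4R,7E,11E,13S,14R)-3,4,13-trihydroxy-17-norcembra-7,11-dien-16,14-olide (14-membered carbocycle trans-fused at C1/C14 to a saturated γ-lactone), via siloxyallylchromium species 14 (not isolated), via bridged chromium alkoxide 15 (not isolated), via silyl ether lactone 16 (not isolated)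
Conditions: CrCl2 (8 equiv), Et3SiCl (3 equiv), degassed DMF, 25 °C, syringe-pump addition of 13 (final 2 mM); then Bu4NF, THF, 0 °C → rt
Reagents that add atoms: none
Why: Proposed new method: divalent chromium reduces the enal of 13 in the presence of Et3SiCl to a 1-siloxyallyl radical, a second CrCl2 traps it as the γ-siloxyallyl species of trivalent chromium 14 (metal on C11), this adds through its oxygen-bearing terminus C13 to the C14 aldehyde in a closed six-membered chair transition state, and the chromium alkoxide on O14 (15) then attacks the δ-lactone carbonyl C16 and releases O3 (16); the closest known reactions are the CrCl2/R3SiCl cross-pinacol-type coupling of enals and enones with aldehydes (between two molecules and, within one molecule, for common ring sizes) and Nozaki–Hiyama–Kishi allylation macrocyclisations, whereas a 14-membered closure with a β-substituted enal followed by acyl transfer in the flask is without precedent. The 14-membered carbocycle closes by intramolecular carbonyl allylation with allyl transposition (C13–C14 bond formed, C11=C12 regenerated), and the γ-lactone closes by 5-exo-trig acyl transfer of O14 onto C16 with opening of the temporary δ-lactone. C13 and its anti relationship to C14 are controlled by the (E)-enol silane geometry inherited from the s-trans enal together with the chair transition state (siloxy group and aldehyde substituent both equatorial), and the E geometry of C11=C12 by the equatorial position of the C10 chain on the chromium-bearing carbon. C14 is controlled by C1: the formyl group sits axial on the trans-disubstituted δ-lactone and should be attacked anti to the C1–C2 bond (Felkin–Anh, with C2 and the bulky C3 carbinol side as the large group and approach over the flat C15–C16 acyl side), which gives 14R and the trans ring fusion. The step needs chemoselectivity (CrCl2 reduces only the conjugated aldehyde, not the saturated aldehyde or the lactone), regioselectivity for C13 over C11 (chromium prefers the carbon-only terminus, which keeps the enol silane conjugated, and reacts through the remote terminus) and cyclisation over oligomerisation (slow addition at high dilution; the trans relationship of C1 and C3 keeps the C4 hydroxyl from masking the aldehyde as a lactol and places O14 within reach of C16). The fluoride work-up removes all silyl groups and completes the acyl transfer to the more stable γ-lactone.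

Step 9
Reactants: 17 triol lactone
Product: 18 3,4,13-tris-O-(triethylsilyl) ether of 17
Conditions: Et3SiOTf, 2,6-lutidine, CH2Cl2, −78 → 0 °C
Reagents that add atoms: triethylsilyl trifluoromethanesulfonate, CC[Si](CC)(CC)OS(=O)(=O)C(F)(F)F
Why: the silyl triflate with 2,6-lutidine silylates secondary and hindered tertiary alcohols alike, masking all three hydroxyl groups for the enolate chemistry of step 10.

Step 10
Reactants: 18 tris-silyl ether lactone
Product: 21 (1R,3S,4R,7E,11E,13S,14R)-3,4,13-tris(triethylsilyloxy)cembra-7,11,15(17)-trien-16,14-olide, via Mannich base 19 (not isolated), via ammonium iodide 20 (not isolated)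
Conditions: LiN(iPr)2, THF, −78 °C; CH2=NMe2+ I− (Eschenmoser's salt), −78 °C → rt; then MeI, MeOH/CH2Cl2, rt; then aq. NaHCO3, EtOAc, rt
Reagents that add atoms: N,N-dimethylmethyleneiminium iodide (Eschenmoser's salt), C=[N+](C)C.[I-]
Why: Mannich reaction of the lactone enolate with Eschenmoser's salt, exhaustive N-methylation and base-induced Hofmann-type elimination is the standard α-methylenation of γ-butyrolactones, and the temporary stereocentre at C15 is destroyed in the elimination.

Step 11
Reactants: 21 tris-silyl α-methylene lactone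
Product: 22 (1R,3S,4R,7E,11E,13S,14R)-3,4,13-trihydroxycembra-7,11,15(17)-trien-16,14-olide (3,13-di-O-deacetylcrassocolide B)
Conditions: HF·pyridine, pyridine/THF, 0 °C → rt
Reagents that add atoms: none
Why: HF·pyridine cleaves the triethylsilyl ethers, the tertiary one included, under non-basic conditions that should neither add to the α-methylene lactone nor cause acyl migration.

Step 12
Reactants: 22 triol α-methylene lactone
Product: 23 Crassocolide B
Conditions: Ac2O, pyridine, 4-(dimethylamino)pyridine (cat.), CH2Cl2, 0 °C → rt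
Reagents that add atoms: acetic anhydride, CC(=O)OC(C)=O
Why: nucleophile-catalysed acetylation should esterify the two secondary alcohols at C3 and C13 much faster than the hindered tertiary C4 hydroxyl, giving the target.

## Compound list

1 | (2E,6E)-farnesol | OC/C=C(\C)CC/C=C(\C)CCC=C(C)C | starting material
2 | (2R,3R)-2,3-epoxyfarnesol | OC[C@H]1O[C@]1(C)CC/C=C(\C)CCC=C(C)C | intermediate
3 | triethyl orthopropiolate (3,3,3-triethoxyprop-1-yne) | C#CC(OCC)(OCC)OCC | starting material
4 | [(2R,3R)-3-[(3E)-4,8-dimethylnona-3,7-dien-1-yl]-3-methyloxiran-2-yl]methyl trifluoromethanesulfonate (not isolated) | FC(F)(F)S(=O)(=O)OC[C@H]1O[C@]1(C)CC/C=C(\C)CCC=C(C)C | intermediate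
5 | (2R,3R)-3-[(3E)-4,8-dimethylnona-3,7-dien-1-yl]-3-methyl-2-(4,4,4-triethoxybut-2-yn-1-yl)oxirane (not isolated) | CCOC(OCC)(OCC)C#CC[C@H]1O[C@]1(C)CC/C=C(\C)CCC=C(C)C | intermediate
6 | ethyl 4-[(2R,3R)-3-[(3E)-4,8-dimethylnona-3,7-dien-1-yl]-3-methyloxiran-2-yl]but-2-ynoate | CCOC(=O)C#CC[C@H]1O[C@]1(C)CC/C=C(\C)CCC=C(C)C | intermediate
7 | ethyl (2Z)-4-[(2R,3R)-3-[(3E)-4,8-dimethylnona-3,7-dien-1-yl]-3-methyloxiran-2-yl]but-2-enoate | CCOC(=O)/C=C\C[C@H]1O[C@]1(C)CC/C=C(\C)CCC=C(C)C | intermediate
8 | (2Z)-4-[(2R,3R)-3-[(3E)-4,8-dimethylnona-3,7-dien-1-yl]-3-methyloxiran-2-yl]but-2-enoic acid (not isolated) | OC(=O)/C=C\C[C@H]1O[C@]1(C)CC/C=C(\C)CCC=C(C)C | intermediate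
9 | (6S)-6-[(2R,5E)-2-hydroxy-6,10-dimethylundeca-5,9-dien-2-yl]-5,6-dihydro-2H-pyran-2-one | O=C1C=CC[C@H](O1)[C@](C)(O)CC/C=C(\C)CCC=C(C)C | intermediate
10 | (6S)-6-[(2R,5E,9E)-2,11-dihydroxy-6,10-dimethylundeca-5,9-dien-2-yl]-5,6-dihydro-2H-pyran-2-one | O=C1C=CC[C@H](O1)[C@](C)(O)CC/C=C(\C)CC/C=C(\C)CO | intermediate
11 | 1,3-dithiane | C1CSCSC1 | starting material
12 | (4R,6S)-4-(1,3-dithian-2-yl)-6-[(2R,5E,9E)-2,11-dihydroxy-6,10-dimethylundeca-5,9-dien-2-yl]oxan-2-one | S1CCCSC1[C@H]2CC(=O)O[C@@H](C2)[C@](C)(O)CC/C=C(\C)CC/C=C(\C)CO | intermediate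
13 | (2E,6E,10R)-10-[(2S,4R)-4-formyl-6-oxooxan-2-yl]-10-hydroxy-2,6-dimethylundeca-2,6-dienal | O=C[C@H]1CC(=O)O[C@@H](C1)[C@](C)(O)CC/C=C(\C)CC/C=C(\C)C=O | intermediate
14 | γ-(triethylsilyloxy)allyl dichloride of trivalent chromium derived from 13: chromium on C11, (E)-enol silane C12=C13, C14 aldehyde and δ-lactone intact (not isolated) | O=C[C@H]1CC(=O)O[C@@H](C1)[C@](C)(O)CC/C=C(\C)CCC([Cr](Cl)Cl)/C(C)=C/O[Si](CC)(CC)CC | intermediate
15 | bridged macrocycle: 14-membered ring closed, 13-O-triethylsilyl, O14 as dichloride alkoxide of trivalent chromium, δ-lactone C16–O3 still spanning C1 and C3 (not isolated) | O=C1C[C@H]2C[C@H](O1)[C@](C)(O)CC/C=C(\C)CC/C=C(\C)[C@H](O[Si](CC)(CC)CC)[C@@H]2O[Cr](Cl)Cl | intermediate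
16 | 13-O-triethylsilyl ether of 17, drawn with free O3 (present as its chromium alkoxide; not isolated) | C1C(=O)O[C@@H]2[C@@H]1C[C@H](O)[C@](C)(O)CC/C=C(\C)CC/C=C(\C)[C@@H]2O[Si](CC)(CC)CC | intermediate
17 | (1R,3S,4R,7E,11E,13S,14R)-3,4,13-trihydroxy-17-norcembra-7,11-dien-16,14-olide | C1C(=O)O[C@@H]2[C@@H]1C[C@H](O)[C@](C)(O)CC/C=C(\C)CC/C=C(\C)[C@@H]2O | intermediate
18 | 3,4,13-tris-O-(triethylsilyl) ether of 17 | C1C(=O)O[C@@H]2[C@@H]1C[C@H](O[Si](CC)(CC)CC)[C@](C)(O[Si](CC)(CC)CC)CC/C=C(\C)CC/C=C(\C)[C@@H]2O[Si](CC)(CC)CC | intermediate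
19 | 15-(dimethylaminomethyl) derivative of 18, expected 15-epimer with the new group anti to C2 (configuration without consequence; not isolated) | CN(C)C[C@H]1C(=O)O[C@@H]2[C@@H]1C[C@H](O[Si](CC)(CC)CC)[C@](C)(O[Si](CC)(CC)CC)CC/C=C(\C)CC/C=C(\C)[C@@H]2O[Si](CC)(CC)CC | intermediate
20 | N-methyl quaternary ammonium iodide of 19 (not isolated) | C[N+](C)(C)C[C@H]1C(=O)O[C@@H]2[C@@H]1C[C@H](O[Si](CC)(CC)CC)[C@](C)(O[Si](CC)(CC)CC)CC/C=C(\C)CC/C=C(\C)[C@@H]2O[Si](CC)(CC)CC.[I-] | intermediate
21 | (1R,3S,4R,7E,11E,13S,14R)-3,4,13-tris(triethylsilyloxy)cembra-7,11,15(17)-trien-16,14-olide | C=C1C(=O)O[C@@H]2[C@@H]1C[C@H](O[Si](CC)(CC)CC)[C@](C)(O[Si](CC)(CC)CC)CC/C=C(\C)CC/C=C(\C)[C@@H]2O[Si](CC)(CC)CC | intermediate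
22 | (1R,3S,4R,7E,11E,13S,14R)-3,4,13-trihydroxycembra-7,11,15(17)-trien-16,14-olide | C=C1C(=O)O[C@@H]2[C@@H]1C[C@H](O)[C@](C)(O)CC/C=C(\C)CC/C=C(\C)[C@@H]2O | intermediate
23 | Crassocolide B | C=C1C(=O)O[C@@H]2[C@@H]1C[C@H](OC(C)=O)[C@](C)(O)CC/C=C(\C)CC/C=C(\C)[C@@H]2OC(C)=O | target

## Step count and risks

Total step count: 12. Longest linear sequence: 12 steps, from (2E,6E)-farnesol.

Steps most likely to fail:

1. Step 8 (proposed new method). What may go wrong: attack on the wrong face of the C14 aldehyde, allyl transfer through C11 instead of C13, or oligomerisation in place of ring closure. The fallback sets out from 13 and closes the same bond by the low-valent titanium (McMurry) pinacol cyclisation, a macrocyclisation known for 14-membered cembranoid glycols: TiCl3(DME)1.5, Zn–Cu couple, DME, slow addition, then DBU in CH2Cl2 to move the acyl group to O14. This radical coupling is expected to favour the threo glycol, that is the (13R)-epimer of 17 F1, beside 17 itself and 14S isomers that would be removed by chromatography. MnO2 in CH2Cl2 should oxidise only the allylic C13 alcohol of F1, giving the 13-oxo lactone F2. Reduction of F2 with Zn(BH4)2 in Et2O at −20 °C, with chelation between the ketone and the ring oxygen on C14 directing hydride to the anti glycol, should give the 13S alcohol, and the fallback comes back to the route at 17.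

2. Step 6. What may go wrong: interference by the two lithium alkoxides, namely directed delivery of the nucleophile to the wrong face, reversible intramolecular oxa-Michael addition of the C4 alkoxide, or 1,2-addition to the lactone carbonyl. The fallback sets out from 10 and replaces the anionic addition by a neutral radical one: decatungstate-photocatalysed C–H addition of 1,3-dioxolane ((n-Bu4N)4[W10O32] cat., 1,3-dioxolane/MeCN, 365 nm). The dioxolan-2-yl radical should add to C1 anti to the C3 substituent and give the trans dioxolane adduct F3. Dess–Martin periodinane with NaHCO3 in CH2Cl2 then oxidises the allylic alcohol to the enal acetal F4, and 1 M HCl in THF at 0 °C hydrolyses the dioxolane, so the fallback comes back to the route at 13.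

3. Step 5. What may go wrong: loss of site selectivity between the two trisubstituted alkenes and over-oxidation of the allylic alcohol. The fallback sets out from 9 and installs the C13 oxygen by olefin cross-metathesis instead of C–H oxidation: methacrolein with the second-generation Hoveyda–Grubbs catalyst in CH2Cl2 at 40 °C should exchange the terminal isopropylidene group for the (E)-2-methyl-enal and give the enal lactone F5. Luche reduction (NaBH4, CeCl3·7H2O, MeOH, −40 °C) of the aldehyde alone then comes back to the route at 10.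

Further compounds
F1 | step 8 | (1R,3S,4R,7E,11E,13R,14R)-3,4,13-trihydroxy-17-norcembra-7,11-dien-16,14-olide (13-epimer of 17) | C1C(=O)O[C@@H]2[C@@H]1C[C@H](O)[C@](C)(O)CC/C=C(\C)CC/C=C(\C)[C@H]2O
F2 | step 8 | (1R,3S,4R,7E,11E,14R)-3,4-dihydroxy-13-oxo-17-norcembra-7,11-dien-16,14-olide | C1C(=O)O[C@@H]2[C@@H]1C[C@H](O)[C@](C)(O)CC/C=C(\C)CC/C=C(\C)C2=O
F3 | step 6 | (4R,6S)-4-(1,3-dioxolan-2-yl)-6-[(2R,5E,9E)-2,11-dihydroxy-6,10-dimethylundeca-5,9-dien-2-yl]oxan-2-one | O1CCOC1[C@H]2CC(=O)O[C@@H](C2)[C@](C)(O)CC/C=C(\C)CC/C=C(\C)CO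
F4 | step 6 | (2E,6E,10R)-10-[(2S,4R)-4-(1,3-dioxolan-2-yl)-6-oxooxan-2-yl]-10-hydroxy-2,6-dimethylundeca-2,6-dienal | O1CCOC1[C@H]2CC(=O)O[C@@H](C2)[C@](C)(O)CC/C=C(\C)CC/C=C(\C)C=O
F5 | step 5 | (2E,6E,10R)-10-hydroxy-2,6-dimethyl-10-[(2S)-6-oxo-3,6-dihydro-2H-pyran-2-yl]undeca-2,6-dienal | O=C1C=CC[C@H](O1)[C@](C)(O)CC/C=C(\C)CC/C=C(\C)C=O
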